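In a one-step world an initial velocity runs on unchanged, and one chemist holds that view of this flask: solid monomer feeds the solution at a constant, zero-order flux. The other expects that flux to fall as the solution fills.

| setting | Friday's | Sunday's | flask |
|---|---|---|---|
| solid monomer | 10 mM | 6.7 mM | 10 mM |
| initiator | 100 µM | 100 µM | 100 µM |
| remark | the very flask that is asked about, followed so far | run made earlier |  |
| time |  |  | 2.0 h |

| run | time / min | monomer in chains / % | free monomer / % |
|---|---|---|---|
| Friday's | 8.00 | 0.9 | 2.2 |
| Friday's | 20.0 | 0.3 | 4.7 |
| Friday's | 40.0 | 1.6 | 8.8 |
| Friday's | 60.0 | 1.3 | 11.9 |
| Sunday's | 4.00 | 0 | 1.5 |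
| Sunday's | 8.00 | 0.4 | 3.5 |
| Sunday's | 20.0 | 0.8 | 7.9 |
| Sunday's | 50.0 | 3.2 | 16.4 |

(readings scatter by 0.5 percentage points)

* amount of monomer in chains at 2.0 h, in percent of the solid monomer charged
* concentration of free monomer in solution at 2.0 h, in percent of saturation

- solid monomer is a solid; its amount is given per volume of the solution
- the analysis behind the earlier runs scatters by 0.5 percentage points, standard deviation
- on the list of suspects stand: initiator -> 2 initiating radical; free monomer + initiating radical -> growing radical + monomer in chains; free monomer + growing radical -> monomer in chains + growing radical; 2 growing radical -> dead chain; solid monomer <-> free monomer; free monomer -> decomposition product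
- at the start none of the solid monomer is in solution

Both count dissolved monomer in mM, c(free monomer) + c(monomer in chains). At 20.0 min, Friday's flask holds 0.500 mM and Sunday's 0.583 mM. Their mean gives 1.62 mM/h, the dissolving flux J, the dissolved concentration gained per hour from a nearly empty solution. Charge divided by J is a clock: for Friday's flask 6.16 h, longer than the asked time, so solid stands on either view.

The constant-flux chemist lets chains grow with the square of time. The last readings of both runs, averaged, then give 8.77% for Friday's flask. The other answers that Friday's dissolved monomer at 60.0 min lies below J times that time, by 3 percentage points of charge against a scatter of 0.5 points. I side with the bend. The forecast, made by the chemist of the falling flux, is 6.5% of the charge in chains and free monomer at 47% of saturation, with the ground “Dissolution therefore doesn't depend on the solid load”.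

The flask gives 5.41% of the charge in chains, below the constant-flux figure, and free monomer at 47.1% of saturation.

    initiator → 2 initiating radical (k = 0.150 /h)
    free monomer + initiating radical → growing radical + monomer in chains (k = 1.60 × 10⁶ /M/s)
    free monomer + growing radical → monomer in chains + growing radical, rate k3*[growing radical]*[free monomer] (k = 3.60 × 10⁷ /M/h)
    2 growing radical → dead chain (k = 1.00 × 10⁸ /M/s)
    solid monomer ⇌ free monomer, rate k5*(cs5 - [free monomer]) while solid is left; crystals form when [free monomer] > cs5 (solubility = 4.10 mM, k = 0.420 /h)
    free monomer → decomposition product (k = 2.60 × 10⁻⁴ /h)

Constant flux was near the truth while the solution stood nearly empty: in the flask free monomer reached 7.74% of saturation at 0.200 h, but 30.5% at 1.00 h. A neighbour charged with 4.0 mM has a clock of 2.47 h, still longer than the asked time, and at 2.00 h it holds solid monomer at 38.2% of its charge.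

The data come from a simulation on assumed constants; the scatter is artificial.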